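Labdane numbering is used. Ring A is opened at C3–C4 and the gem-dimethyl carbon C4 is tied back to C7, so the precursor is a pinane, not a decalin: ring B is the six-membered ring of (–)-verbenone, and its CMe2 bridge (C4, bonded to C5 and C7) stores C4 and shields one face while C10 and C9 are built. The route exploits quaternary C4 beside carbinol C3 in ring A and its 1,3-relation to oxygenated C7 in ring B. In one operation, H-atom transfer to C8=C17 breaks the strained C7–C4 bond, and the freed C4 radical adds to the C3 aldehyde, closing ring A as a trans-decalin, setting C3 and leaving C7=C8 for the allylic alcohol.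

Key step: step 7

Remark: pinane C2, C3, C4, C5, C7, C1 and C6 become labdane C8, C9, C10, C5, C6, C7 and C4. "Bridge face" is the face of ring B that carries the CMe2 bridge and later C20. (1S,5S)-(–)-verbenone is assumed to be used in enantiopure form, and it maps onto the ent-labdane series of the target.

Step 1
Reactants: 1 methyl but-2-ynoate
Product: 2 methyl (Z)-3-iodobut-2-enoate
Conditions: NaI, AcOH, 110 °C
Reagents that add atoms: sodium iodide, [Na+].[I-]
Why: Hydroiodination of an ynoate (conjugate addition of iodide, then anti protonation) should give the (Z)-β-iodoenoate, which fixes the later C13=C14 geometry.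

Step 2
Reactants: 3 (1S,5S)-(–)-verbenone; 4 2-(2-bromoethyl)-1,3-dioxolane
Product: 6 TMS enol ether of the C10-alkylated nopinone, via Grignard reagent 5 (not isolated)
Conditions: 4, Mg, THF, 30 °C; then CuBr·SMe2 (10 mol%), TMSCl, DMPU, 3, THF, −78 to −20 °C; Et3N, cold aq. NaHCO3
Reagents that add atoms: chlorotrimethylsilane, C[Si](C)(C)Cl
Why: In this copper-catalysed, TMSCl-accelerated conjugate addition of a Grignard reagent the CMe2 bridge blocks one enone face, so the C1–C3 chain should enter C10 anti to the bridge and leave the C20 methyl on the bridge face.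

Step 3
Reactants: 6 TMS enol ether of the C10-alkylated nopinone
Product: 10 3-methylene nopinone (C9=C11 enone), via lithium enolate 7 (not isolated), via Mannich base 8 (not isolated), via methiodide 9 (not isolated)
Conditions: MeLi, THF, 0 °C; CH2=NMe2+ I−, −78 °C to rt; MeI, rt; DBU, rt
Reagents that add atoms: Eschenmoser's salt (N,N-dimethylmethyleneiminium iodide), C=[N+](C)C.[I-]
Why: Enolate release, Mannich reaction with Eschenmoser's salt and Hofmann-type elimination is the standard α-methylenation, and only C9 can react because the other α-carbon (C7) is a bridgehead.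

Step 4
Reactants: 10 3-methylene nopinone (C9=C11 enone); 2 methyl (Z)-3-iodobut-2-enoate
Product: 13 nopinone carrying the full (Z)-enoate side chain at C9, via alkylzinc enol ether 11 (not isolated), via coupled enol ether 12 (not isolated)
Conditions: CH2(ZnI)2 (from CH2I2, Zn, cat. PbCl2, THF), TMSCl, THF, rt; then 2, PdCl2(dppf) (5 mol%), 40 °C; then 10% aq. citric acid, THF, 0 °C
Reagents that add atoms: bis(iodozincio)methane, I[Zn]C[Zn]I (made in the flask from diiodomethane, ICI, and zinc)
Why: 1,4-Addition of a gem-dizinc reagent to an s-cis enone followed by Negishi coupling of the remaining primary C–Zn bond (with retention of the iodide geometry) is a known sequential coupling, and kinetic protonation of the enol ether anti to the bridge should set C9 with the side chain on the bridge face, cis to C20.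

Step 5
Reactants: 13 nopinone carrying the full (Z)-enoate side chain at C9
Product: 14 2-methylenepinane acetal (C8=C17)
Conditions: Zn, CH2Br2, TiCl4, THF–CH2Cl2, 0 °C to rt
Reagents that add atoms: dibromomethane, BrCBr
Why: The Takai–Lombardo methylenation is non-basic, so it should convert the hindered, epimerizable ketone into the exocyclic olefin without disturbing C9, the ester or the (Z)-enoate.

Step 6
Reactants: 14 2-methylenepinane acetal (C8=C17)
Product: 15 2-methylenepinane aldehyde
Conditions: PPTS (cat.), acetone–H2O, 45 °C
Reagents that add atoms: water, O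
Why: PPTS-buffered acetal hydrolysis should be mild enough to spare the acid-sensitive methylenepinane, and C9 is no longer epimerizable once the ketone is gone.

Step 7
Reactants: 15 2-methylenepinane aldehyde
Product: 16 methyl (13Z)-ent-3β-hydroxylabda-7,13-dien-15-oate
Conditions: Fe(acac)3 (30 mol%), PhSiH3 (2.5 equiv, syringe pump), degassed i-PrOH (0.01 M), 60 °C
Reagents that add atoms: none
Why: Proposed new method: an iron hydride made from Fe(acac)3 and PhSiH3 delivers H• to the terminal carbon C17 of the 1,1-disubstituted olefin, the tertiary cyclobutylcarbinyl radical at C8 opens by β-scission of the strained C7–C4 bond to the C7=C8 olefin and the tertiary C4 radical, this radical adds to the C3 aldehyde, and the alkoxyl radical is reduced by Fe(II) and protonated by the alcohol. The closest known reaction types are the MHAT-induced ring opening of β-pinene-type olefins (radical clock, retrocycloisomerization) and the Fe(acac)3/PhSiH3 reductive radical cyclization of alkene-tethered carbonyl compounds, which have not been run as one cascade. Ring A closes by 6-exo-trig attack of C4 on the C3=O carbon, and because the C5–C4 and C10–C1 bonds are already trans on ring B the product can only be the trans-decalin. C3 is the only new stereocenter and is controlled by the chair transition state, in which the carbonyl oxygen lies equatorial to avoid 1,3-diaxial contacts with H1 and H5, so the hydroxyl should end up on the face of C20. The step needs chemoselective H• transfer to C8=C17 and ring closure faster than reduction of the C4 radical: the β,β-disubstituted enoate and the new trisubstituted olefin are poor MHAT acceptors, release of cyclobutane strain makes the scission fast and irreversible, and slow silane addition at high dilution keeps bimolecular quenching slow.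

Step 8
Reactants: 16 methyl (13Z)-ent-3β-hydroxylabda-7,13-dien-15-oate
Product: 18 7,8-epoxide on the C20 face, via bromohydrin 17 (not isolated)
Conditions: NBS, acetone–H2O, 0 °C; then K2CO3, MeOH, rt
Reagents that add atoms: water, O
Why: In this halohydrin formation and Williamson-type closure Br+ should add anti to C20, water should open the bromonium ion trans-diaxially at tertiary C8, and the intramolecular SN2 at C7 then places the epoxide oxygen on the C20 face, which is the configuration needed at C7.

Step 9
Reactants: 18 7,8-epoxide on the C20 face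
Product: 19 methyl (13Z)-ent-3β,7β-dihydroxylabda-8(17),13-dien-15-oate (target)
Conditions: Cp2TiCl2 (3 equiv), Mn dust, degassed THF, rt; then aq. NaH2PO4
Reagents that add atoms: none
Why: Titanocene(III) opening of the epoxide should give the tertiary C8 radical with the C7–O bond and its configuration intact, and β-hydrogen abstraction from the least hindered C17 methyl by a second Cp2TiCl gives the exocyclic allylic alcohol, a known epoxide-to-allylic-alcohol isomerization.

Compound list
1 | methyl but-2-ynoate | CC#CC(=O)OC | starting material
2 | methyl (Z)-3-iodobut-2-enoate | I/C(C)=C\C(=O)OC | intermediate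
3 | (1S,5S)-(–)-verbenone, (1S,5S)-4,6,6-trimethylbicyclo[3.1.1]hept-3-en-2-one | CC1=CC(=O)[C@H]2C[C@@H]1C2(C)C | starting material
4 | 2-(2-bromoethyl)-1,3-dioxolane | BrCCC1OCCO1 | starting material
5 | [2-(1,3-dioxolan-2-yl)ethyl]magnesium bromide | Br[Mg]CCC1OCCO1 | intermediate
6 | 4-[2-(1,3-dioxolan-2-yl)ethyl]-4,6,6-trimethyl-2-(trimethylsilyloxy)bicyclo[3.1.1]hept-2-ene, chain anti and methyl syn to the CMe2 bridge | C[Si](C)(C)OC1=C[C@](C)(CCC2OCCO2)[C@@H]3C[C@H]1C3(C)C | intermediate
7 | lithium enolate corresponding to 6 | [Li]OC1=C[C@](C)(CCC2OCCO2)[C@@H]3C[C@H]1C3(C)C | intermediate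
8 | 3-(dimethylaminomethyl) ketone (Mannich base), aminomethyl group anti to the bridge | O=C1[C@H]3C[C@H](C3(C)C)[C@@](C)(CCC2OCCO2)[C@H]1CN(C)C | intermediate
9 | methiodide of 8 | O=C1[C@H]3C[C@H](C3(C)C)[C@@](C)(CCC2OCCO2)[C@H]1C[N+](C)(C)C.[I-] | intermediate
10 | 4-[2-(1,3-dioxolan-2-yl)ethyl]-4,6,6-trimethyl-3-methylenebicyclo[3.1.1]heptan-2-one | O=C1[C@H]3C[C@H](C3(C)C)[C@@](C)(CCC2OCCO2)C1=C | intermediate
11 | TMS enol ether bearing a 2-(iodozincio)ethyl group at C9 | C[Si](C)(C)OC1=C(CC[Zn]I)[C@](C)(CCC2OCCO2)[C@@H]3C[C@H]1C3(C)C | intermediate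
12 | TMS enol ether bearing the (Z)-enoate side chain at C9 | C[Si](C)(C)OC1=C(CC/C(C)=C\C(=O)OC)[C@](C)(CCC2OCCO2)[C@@H]3C[C@H]1C3(C)C | intermediate
13 | methyl (Z)-5-(2-oxopinan-3-yl)-3-methylpent-2-enoate with the acetal chain at C10, side chain at C9 syn to the bridge and cis to C20 | O=C1[C@H]3C[C@H](C3(C)C)[C@@](C)(CCC2OCCO2)[C@@H]1CC/C(C)=C\C(=O)OC | intermediate
14 | 2-methylene analogue of 13 (C8=C17) | C=C1[C@H]3C[C@H](C3(C)C)[C@@](C)(CCC2OCCO2)[C@@H]1CC/C(C)=C\C(=O)OC | intermediate
15 | aldehyde from 14 (3-oxopropyl chain at C10) | C=C1[C@H]3C[C@H](C3(C)C)[C@@](C)(CCC=O)[C@@H]1CC/C(C)=C\C(=O)OC | intermediate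
16 | methyl (13Z)-ent-3β-hydroxylabda-7,13-dien-15-oate (trans-decalin, equatorial 3-OH on the C20 face) | CC1=CC[C@@H]2C(C)(C)[C@H](O)CC[C@@]2(C)[C@@H]1CC/C(C)=C\C(=O)OC | intermediate
17 | trans-diaxial bromohydrin, 7-Br anti to C20 and 8-OH on the C20 face | C[C@@]1(O)[C@@H](Br)C[C@@H]2C(C)(C)[C@H](O)CC[C@@]2(C)[C@@H]1CC/C(C)=C\C(=O)OC | intermediate
18 | methyl (13Z)-ent-7β,8β-epoxy-3β-hydroxylabd-13-en-15-oate (epoxide oxygen on the C20 face) | C[C@@]12O[C@@H]1C[C@@H]3C(C)(C)[C@H](O)CC[C@@]3(C)[C@@H]2CC/C(C)=C\C(=O)OC | intermediate
19 | methyl (13Z)-ent-3β,7β-dihydroxylabda-8(17),13-dien-15-oate | C=C1[C@H](O)C[C@@H]2C(C)(C)[C@H](O)CC[C@@]2(C)[C@@H]1CC/C(C)=C\C(=O)OC | target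

Total step count: 9. Longest linear sequence: 8 (steps 2 to 9).

Steps most likely to fail

Step 7. The C4 radical may be quenched by hydrogen donors before it closes. The addition to the aldehyde may also revert by β-scission of the alkoxyl radical, or the oxygen may take the axial position in the transition state. The fallback stages the cascade into known reactions and sets out from 14. A cobalt(salen)-catalysed MHAT retrocycloisomerization (cat. Co(salen)Cl, cat. PhSiH3, benzene, rt) should open the cyclobutane to the monocyclic isopropenyl diene acetal F1. PPTS hydrolysis then gives the diene aldehyde F2. The established Fe(acac)3/PhSiH3 alkene–carbonyl radical cyclization, selective for the 1,1-disubstituted isopropenyl group, closes ring A and comes back to the route at 16.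

Step 4. The gem-dizinc reagent may add incompletely or react at both C–Zn bonds, β-hydride elimination may compete in the sp3–sp2 coupling, and protonation may occur from the bridge face or C9 may epimerize afterwards. The fallback separates the events through an isolable organoboron compound and sets out from 10. A copper-catalysed 1,4-addition of bis(pinacolatoboryl)methane, with protonation anti to the bridge, gives the γ-boryl ketone F3. A Suzuki–Miyaura coupling of F3 with 2 (Pd(OAc)2, RuPhos, K2CO3, toluene–H2O) comes back to the route at 13.

Step 9. Hydrogen abstraction may take place at C9 instead of C17, the C8 radical may add 5-exo to the enoate, or the epoxide may be deoxygenated. The fallback sets C7 by oxidation and reduction instead, sets out from 16 and bypasses steps 8 and 9. A Schenck ene reaction (O2, hν, tetraphenylporphyrin, CH2Cl2, −20 °C) on the face anti to C20 gives the allylic hydroperoxide F4. PPh3 reduces it to the 7-epimeric axial allylic alcohol F5. MnO2 oxidizes only the allylic alcohol to the exocyclic enone F6. Luche reduction (NaBH4, CeCl3, MeOH, −78 °C), with axial hydride delivery anti to C20, comes back to the route at 19.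

Further compounds
F1 | step 7 | monocyclic isopropenyl diene acetal (C7=C8 olefin, isopropenyl at C5, acetal chain at C10) | CC1=CC[C@H](C(C)=C)[C@@](C)(CCC2OCCO2)[C@@H]1CC/C(C)=C\C(=O)OC
F2 | step 7 | diene aldehyde from F1 | CC1=CC[C@H](C(C)=C)[C@@](C)(CCC=O)[C@@H]1CC/C(C)=C\C(=O)OC
F3 | step 4 | γ-boryl ketone, 2-(pinacolatoboryl)ethyl group at C9 syn to the bridge | O=C1[C@H]3C[C@H](C3(C)C)[C@@](C)(CCC2OCCO2)[C@@H]1CCB4OC(C)(C)C(C)(C)O4
F4 | step 9 | allylic hydroperoxide, 7-OOH anti to C20, 8(17)-ene | C=C1[C@@H](OO)C[C@@H]2C(C)(C)[C@H](O)CC[C@@]2(C)[C@@H]1CC/C(C)=C\C(=O)OC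
F5 | step 9 | 7-epimer of 19 (axial 7-OH anti to C20) | C=C1[C@@H](O)C[C@@H]2C(C)(C)[C@H](O)CC[C@@]2(C)[C@@H]1CC/C(C)=C\C(=O)OC
F6 | step 9 | 7-oxo-8(17)-ene (exocyclic enone) | C=C1C(=O)C[C@@H]2C(C)(C)[C@H](O)CC[C@@]2(C)[C@@H]1CC/C(C)=C\C(=O)OC
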